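**Retrosynthetic overview**
- Target ⇒ tris-MOM flavanone (global acetal cleavage last).
- Flavanone C2–aryl bond ⇒ Rh-catalysed asymmetric 1,4-addition of a 4-(MOMO)phenylboron species (from the aryl bromide) to a 6-(piperidinyl)chromone; this sets C2.
- Chromone (pyranone ring, formed last) ⇒ phenol by ortho-acetylation and enaminone annulation. The phenol oxygen comes from Ir C–H borylation/oxidation para to the piperidine, so it becomes O1 and the piperidine ends at C6, not C8.
- Piperidine ring ⇒ enantioselective Stevens 1,2-shift (radical-pair, non-concerted) ring expansion of an N-benzyl-N-methylpyrrolidinium ylide; this sets the piperidine stereocentre.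
- Pyrrolidinium salt ⇒ resorcinol bis-MOM ether by ortho-lithiation, N-formylpyrrolidine, reduction and N-methylation. Ring order: pyrrolidine (bought) → piperidine → pyranone.

Assumption: 1 and 16 are bought as MOM ethers; the sparteine enantiomer (step 3) is chosen empirically, both being commercial; the sense of induction of the (S)-ligand (step 7) is assigned by analogy (Hayashi model), and the commercial antipode is used if it proves opposite.

**Route**

Step 1
Reactants: 1 1,3-bis(methoxymethoxy)benzene; 2 pyrrolidine-1-carbaldehyde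
Product: 6 1-{[2,6-bis(methoxymethoxy)phenyl]methyl}pyrrolidine, via aryllithium 3 (not isolated), via lithium hemiaminolate 4 (not isolated), via iminium acetate 5 (not isolated)
Conditions: n-BuLi, THF, 0 °C → rt; 2, −78 → 0 °C; then AcOH, NaBH(OAc)3, rt
Reagents that add atoms: n-butyllithium, [Li]CCCC (lithium of 3 and 4 only); acetic acid, CC(=O)O (acetate of 5 only)
Why: Directed ortho-metalation between the two OMOM groups, addition to the formamide to a stable tetrahedral hemiaminolate, acid ionisation to the aryl-stabilised iminium ion and its reduction (one-pot formylation/reductive amination, the formamide supplying both CH and the amine); no stereocentre.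

Step 2
Reactants: 6 1-{[2,6-bis(methoxymethoxy)phenyl]methyl}pyrrolidine
Product: 7 1-{[2,6-bis(methoxymethoxy)phenyl]methyl}-1-methylpyrrolidin-1-ium trifluoromethanesulfonate
Conditions: MeOTf, Et2O, 0 °C → rt; filter the salt
Reagents that add atoms: methyl trifluoromethanesulfonate, COS(=O)(=O)C(F)(F)F
Why: Menshutkin N-methylation of a tertiary amine; the non-nucleophilic triflate counter-ion cannot debenzylate the electron-rich benzylammonium salt.

Step 3
Reactants: 7 1-{[2,6-bis(methoxymethoxy)phenyl]methyl}-1-methylpyrrolidin-1-ium trifluoromethanesulfonate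
Product: 9 (2S)-2-[2,6-bis(methoxymethoxy)phenyl]-1-methylpiperidine, via lithiated ammonium ylide 8 (not isolated)
Conditions: s-BuLi, sparteine (the enantiomer that gives 9), toluene/Et2O (suspension), −78 → 0 °C
Reagents that add atoms: none
Why: Proposed new method: an enantioselective Stevens [1,2]-shift ring expansion under external chiral-ligand control — s-BuLi·sparteine removes one of the two enantiotopic benzylic protons of 7; the C-lithiated ylide 8 is kept pyramidal and configurationally defined by chelation of lithium to an ortho OMOM oxygen and by the twisted 2,6-disubstituted aryl ring (which also blocks the competing [2,3] Sommelet–Hauser path, since neither ortho carbon can rearomatise); homolysis of an N–CH2 ring bond gives a tethered singlet diradical that recombines within the same molecule faster than C–N rotation, so the carbanion configuration is relayed to C2 of the piperidine (S); the closest known reaction types are the base-induced Stevens rearrangement of benzylic ammonium ylides (racemic, ring expansions included), the alkyllithium/chiral-ligand-controlled enantioselective [1,2]-Wittig rearrangement of benzyl ethers, and N-to-C chirality transfer in Stevens shifts of proline-derived ammonium ylides.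

Step 4
Reactants: 9 (2S)-2-[2,6-bis(methoxymethoxy)phenyl]-1-methylpiperidine
Product: 11 3,5-bis(methoxymethoxy)-4-[(2S)-1-methylpiperidin-2-yl]phenol, via aryl pinacol boronate 10 (not isolated)
Conditions: B2pin2, [Ir(OMe)(cod)]2 (1.5 mol%), 4,4′-di-tert-butyl-2,2′-bipyridine (3 mol%), THF, 80 °C; then aq. H2O2, NaOH, 0 °C, 30 min; Na2S2O3
Reagents that add atoms: bis(pinacolato)diboron, CC1(C)OB(OC1(C)C)B1OC(C)(C)C(C)(C)O1 (boronate of 10 only); hydrogen peroxide, OO
Why: Sterically governed Ir-catalysed aromatic C–H borylation reaches only the ring C–H with no ortho substituent (para to the piperidine), and peroxide oxidation of the C–B bond gives the phenol (short, cold oxidation spares the hindered amine); the stereocentre is untouched.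

Step 5
Reactants: 11 3,5-bis(methoxymethoxy)-4-[(2S)-1-methylpiperidin-2-yl]phenol
Product: 13 1-{6-hydroxy-2,4-bis(methoxymethoxy)-3-[(2S)-1-methylpiperidin-2-yl]phenyl}ethan-1-one, via bromomagnesium phenoxide 12 (not isolated)
Conditions: EtMgBr (1.0 equiv), Et2O, 0 °C; switch to toluene; AcCl (1.1 equiv), 0 °C → rt
Reagents that add atoms: ethylmagnesium bromide, CC[Mg]Br (magnesium and bromine of 12 only); acetyl chloride, CC(Cl)=O
Why: Magnesium-templated ortho-coordinated Friedel–Crafts acylation of a bromomagnesium phenoxide (both ortho carbons equivalent, ring strongly activated), run without protic or strong Lewis acid so the MOM ethers survive.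

Step 6
Reactants: 13 1-{6-hydroxy-2,4-bis(methoxymethoxy)-3-[(2S)-1-methylpiperidin-2-yl]phenyl}ethan-1-one
Product: 15 5,7-bis(methoxymethoxy)-6-[(2S)-1-methylpiperidin-2-yl]-4H-chromen-4-one, via enaminone 14 (not isolated)
Conditions: DMF-DMA, toluene, 70 °C; then AcOH, CH2Cl2, rt
Reagents that add atoms: N,N-dimethylformamide dimethyl acetal, COC(OC)N(C)C
Why: Enaminone chromone synthesis — condensation of the methyl ketone with the amide acetal, then intramolecular addition–elimination of the single free phenol with loss of Me2NH, so only one regioisomer can form.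

Step 7
Reactants: 15 5,7-bis(methoxymethoxy)-6-[(2S)-1-methylpiperidin-2-yl]-4H-chromen-4-one; 16 1-bromo-4-(methoxymethoxy)benzene
Product: 20 (2S)-5,7-bis(methoxymethoxy)-2-[4-(methoxymethoxy)phenyl]-6-[(2S)-1-methylpiperidin-2-yl]-2,3-dihydro-4H-chromen-4-one, via aryllithium 17 (not isolated), via lithium aryltrimethoxyborate 18 (not isolated), via arylboronic acid 19 (not isolated)
Conditions: 16 (2 equiv), n-BuLi, THF, −78 °C; B(OMe)3, → rt; AcOH (1 equiv per Li), H2O; then 15, [Rh(OH)(cod)]2 (2.5 mol%), (S)-MeO-F12-BIPHEP (5.5 mol%), toluene/H2O, 40 °C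
Reagents that add atoms: n-butyllithium, [Li]CCCC (lithium of 17 and 18 only); trimethyl borate, COB(OC)OC (boron and methoxy groups of 18, boron of 19 only); water, O (hydroxy groups of 19 only)
Why: Hayashi–Miyaura Rh-catalysed asymmetric 1,4-addition of an arylboronic acid (made in situ by Br/Li exchange and borylation, buffered so the chromone is not ring-opened) to a chromone with the electron-poor atropisomeric bisphosphine (S)-(6,6′-dimethoxybiphenyl-2,2′-diyl)bis[bis(3,4,5-trifluorophenyl)phosphane]; the catalyst alone selects the face and sets C2 as S, the remote piperidine centre having no influence.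

Step 8
Reactants: 20 (2S)-5,7-bis(methoxymethoxy)-2-[4-(methoxymethoxy)phenyl]-6-[(2S)-1-methylpiperidin-2-yl]-2,3-dihydro-4H-chromen-4-one
Product: 21 (2S)-5,7-dihydroxy-2-(4-hydroxyphenyl)-6-[(2S)-1-methylpiperidin-2-yl]-2,3-dihydro-4H-chromen-4-one
Conditions: HCl (2 M in MeOH), 40 °C; then aq. NaHCO3 to pH 7–8
Reagents that add atoms: none
Why: Acid-catalysed acetal exchange removes the three MOM groups as dimethoxymethane; mild acid and neutralisation without excess base avoid retro-oxa-Michael epimerisation at C2 and quinone-methide opening at the benzylic amine centre.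

**Compound list**
1 | 1,3-bis(methoxymethoxy)benzene | COCOc1cccc(OCOC)c1 | starting material
2 | pyrrolidine-1-carbaldehyde | O=CN1CCCC1 | starting material
3 | [2,6-bis(methoxymethoxy)phenyl]lithium | [Li]c1c(OCOC)cccc1OCOC | intermediate (not isolated)
4 | lithium [2,6-bis(methoxymethoxy)phenyl](pyrrolidin-1-yl)methanolate, racemic | [Li]OC(c1c(OCOC)cccc1OCOC)N1CCCC1 | intermediate (not isolated)
5 | 1-{[2,6-bis(methoxymethoxy)phenyl]methylidene}pyrrolidin-1-ium acetate | COCOc1cccc(OCOC)c1C=[N+]1CCCC1.CC(=O)[O-] | intermediate (not isolated)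
6 | 1-{[2,6-bis(methoxymethoxy)phenyl]methyl}pyrrolidine | COCOc1cccc(OCOC)c1CN1CCCC1 | intermediate
7 | 1-{[2,6-bis(methoxymethoxy)phenyl]methyl}-1-methylpyrrolidin-1-ium trifluoromethanesulfonate | COCOc1cccc(OCOC)c1C[N+]1(C)CCCC1.[O-]S(=O)(=O)C(F)(F)F | intermediate
8 | [2,6-bis(methoxymethoxy)phenyl](1-methylpyrrolidin-1-ium-1-yl)methanide, as its lithium–sparteine complex | COCOc1cccc(OCOC)c1[CH-][N+]1(C)CCCC1 | intermediate (not isolated)
9 | (2S)-2-[2,6-bis(methoxymethoxy)phenyl]-1-methylpiperidine | CN1CCCC[C@H]1c1c(OCOC)cccc1OCOC | intermediate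
10 | (2S)-2-[2,6-bis(methoxymethoxy)-4-(4,4,5,5-tetramethyl-1,3,2-dioxaborolan-2-yl)phenyl]-1-methylpiperidine | CN1CCCC[C@H]1c1c(OCOC)cc(cc1OCOC)B1OC(C)(C)C(C)(C)O1 | intermediate (not isolated)
11 | 3,5-bis(methoxymethoxy)-4-[(2S)-1-methylpiperidin-2-yl]phenol | CN1CCCC[C@H]1c1c(OCOC)cc(O)cc1OCOC | intermediate
12 | bromomagnesium 3,5-bis(methoxymethoxy)-4-[(2S)-1-methylpiperidin-2-yl]phenoxide | CN1CCCC[C@H]1c1c(OCOC)cc(O[Mg]Br)cc1OCOC | intermediate (not isolated)
13 | 1-{6-hydroxy-2,4-bis(methoxymethoxy)-3-[(2S)-1-methylpiperidin-2-yl]phenyl}ethan-1-one | CN1CCCC[C@H]1c1c(OCOC)cc(O)c(C(C)=O)c1OCOC | intermediate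
14 | (2E)-3-(dimethylamino)-1-{6-hydroxy-2,4-bis(methoxymethoxy)-3-[(2S)-1-methylpiperidin-2-yl]phenyl}prop-2-en-1-one | CN1CCCC[C@H]1c1c(OCOC)cc(O)c(C(=O)/C=C/N(C)C)c1OCOC | intermediate (not isolated)
15 | 5,7-bis(methoxymethoxy)-6-[(2S)-1-methylpiperidin-2-yl]-4H-chromen-4-one | CN1CCCC[C@H]1c1c(OCOC)cc2occc(=O)c2c1OCOC | intermediate
16 | 1-bromo-4-(methoxymethoxy)benzene | COCOc1ccc(Br)cc1 | starting material
17 | [4-(methoxymethoxy)phenyl]lithium | [Li]c1ccc(OCOC)cc1 | intermediate (not isolated)
18 | lithium trimethoxy[4-(methoxymethoxy)phenyl]borate | [Li+].COCOc1ccc(cc1)[B-](OC)(OC)OC | intermediate (not isolated)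
19 | [4-(methoxymethoxy)phenyl]boronic acid | COCOc1ccc(cc1)B(O)O | intermediate (not isolated)
20 | (2S)-5,7-bis(methoxymethoxy)-2-[4-(methoxymethoxy)phenyl]-6-[(2S)-1-methylpiperidin-2-yl]-2,3-dihydro-4H-chromen-4-one | CN1CCCC[C@H]1c1c(OCOC)cc2c(c1OCOC)C(=O)C[C@@H](c1ccc(OCOC)cc1)O2 | intermediate
21 | (2S)-5,7-dihydroxy-2-(4-hydroxyphenyl)-6-[(2S)-1-methylpiperidin-2-yl]-2,3-dihydro-4H-chromen-4-one | CN1CCCC[C@H]1c1c(O)cc2c(c1O)C(=O)C[C@@H](c1ccc(O)cc1)O2 | target

**Step count and risks**
Total steps: 8. Longest linear sequence: 8 (1 → 21); 16 enters in step 7 without a separate step.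

Three steps most likely to fail:

Step 3 (the proposed new enantioselective ring expansion; the main risk is low enantioselectivity). The fallback sets out from 7 and comes back at 9. Compound 7 is rearranged with an achiral base (KOt-Bu, THF/DMSO, rt) in an ordinary Stevens ring expansion to racemic 2-[2,6-bis(methoxymethoxy)phenyl]-1-methylpiperidine F1. F1 is resolved by crystallising the (2S)-amine hydrogen O,O′-di-p-toluoyltartrate salt F2 from EtOH (using the enantiomer of the acid whose (S)-amine salt crystallises first). Aqueous NaOH then frees 9.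

Step 5 (C- versus O-acylation of the phenoxide, and MOM survival). The fallback sets out from 11 and comes back at 15, bypassing 13 and step 6. Ortho-formylation of 11 (MgCl2, Et3N, paraformaldehyde, MeCN, reflux) gives 6-hydroxy-2,4-bis(methoxymethoxy)-3-[(2S)-1-methylpiperidin-2-yl]benzaldehyde F3. Ethynylmagnesium bromide (THF, 0 °C) gives the propargylic alcohol 1-{6-hydroxy-2,4-bis(methoxymethoxy)-3-[(2S)-1-methylpiperidin-2-yl]phenyl}prop-2-yn-1-ol F4 as both carbinol epimers. MnO2 (CH2Cl2) oxidises it to the ynone 1-{6-hydroxy-2,4-bis(methoxymethoxy)-3-[(2S)-1-methylpiperidin-2-yl]phenyl}prop-2-yn-1-one F5, which closes by 6-endo oxa-Michael addition (cat. K2CO3) to 15.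

Step 7 (hindered, amine-bearing chromone; in situ boron reagent; catalyst inhibition or ring opening). The fallback sets out from 13 and 16 and comes back at 20. Aryllithium 17 (from 16, n-BuLi) is quenched with DMF to 4-(methoxymethoxy)benzaldehyde F6. Claisen–Schmidt condensation with 13 (KOH, EtOH, rt) gives the chalcone (2E)-1-{6-hydroxy-2,4-bis(methoxymethoxy)-3-[(2S)-1-methylpiperidin-2-yl]phenyl}-3-[4-(methoxymethoxy)phenyl]prop-2-en-1-one F7. Oxa-Michael cyclisation (NaOAc, EtOH, reflux) gives 20 together with its (2R)-epimer (2R)-5,7-bis(methoxymethoxy)-2-[4-(methoxymethoxy)phenyl]-6-[(2S)-1-methylpiperidin-2-yl]-2,3-dihydro-4H-chromen-4-one F8. The two diastereomers are separated by preparative HPLC, and F8 is recycled by base re-equilibration through F7.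

**Further compounds**
F1 | step 3 | racemic 2-[2,6-bis(methoxymethoxy)phenyl]-1-methylpiperidine | CN1CCCCC1c1c(OCOC)cccc1OCOC
F2 | step 3 | (2S)-2-[2,6-bis(methoxymethoxy)phenyl]-1-methylpiperidin-1-ium hydrogen 2,3-bis(4-methylbenzoyloxy)butanedioate (one enantiomer of the tartrate, its hand not drawn) | C[NH+]1CCCC[C@H]1c1c(OCOC)cccc1OCOC.[O-]C(=O)C(OC(=O)c1ccc(C)cc1)C(OC(=O)c1ccc(C)cc1)C(O)=O
F3 | step 5 | 6-hydroxy-2,4-bis(methoxymethoxy)-3-[(2S)-1-methylpiperidin-2-yl]benzaldehyde | CN1CCCC[C@H]1c1c(OCOC)cc(O)c(C=O)c1OCOC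
F4 | step 5 | 1-{6-hydroxy-2,4-bis(methoxymethoxy)-3-[(2S)-1-methylpiperidin-2-yl]phenyl}prop-2-yn-1-ol, both carbinol epimers | CN1CCCC[C@H]1c1c(OCOC)cc(O)c(C(O)C#C)c1OCOC
F5 | step 5 | 1-{6-hydroxy-2,4-bis(methoxymethoxy)-3-[(2S)-1-methylpiperidin-2-yl]phenyl}prop-2-yn-1-one | CN1CCCC[C@H]1c1c(OCOC)cc(O)c(C(=O)C#C)c1OCOC
F6 | step 7 | 4-(methoxymethoxy)benzaldehyde | COCOc1ccc(C=O)cc1
F7 | step 7 | (2E)-1-{6-hydroxy-2,4-bis(methoxymethoxy)-3-[(2S)-1-methylpiperidin-2-yl]phenyl}-3-[4-(methoxymethoxy)phenyl]prop-2-en-1-one | CN1CCCC[C@H]1c1c(OCOC)cc(O)c(C(=O)/C=C/c2ccc(OCOC)cc2)c1OCOC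
F8 | step 7 | (2R)-5,7-bis(methoxymethoxy)-2-[4-(methoxymethoxy)phenyl]-6-[(2S)-1-methylpiperidin-2-yl]-2,3-dihydro-4H-chromen-4-one | CN1CCCC[C@H]1c1c(OCOC)cc2c(c1OCOC)C(=O)C[C@H](c1ccc(OCOC)cc1)O2
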